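**Retrosynthetic overview**
1. Target 23 comes from dibromide 22 by double hydrodebromination. The two bromines (C6 of the 8-linked flavan unit A, C8 of the 6-linked flavan unit B) only serve to leave one reactive site on each partner.
2. The key C–C bond (Ar–CH2–Ar) is made by Michael-type 1,4-addition of bromophenol 13, through C6, to the ortho-quinone methide 21 released from the Mannich-base salt of 19.
3. Both 13 and 19 come from one common (2S)-8-bromoflavan 12.
4. Each pyran ring is closed before the coupling: 12 from flavan 11, which is formed by intramolecular Mitsunobu etherification (inversion) of the (R)-carbinol 10 obtained by CBS reduction.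
5. The C6–C3–C6 skeleton comes from a Claisen–Schmidt aldol condensation of aldehyde 4 (from 2,4,6-trihydroxybenzaldehyde 1) with acetophenone 5.

Assumption: the code is taken to mean exactly the (2S,2'S) structure of the given SMILES; simple commercial reagents (MOMCl, MeI, BnBr, NBS, DMF, Me2NH) are named in the steps and not numbered.

**Route**

Step 1
Reactants: 1 2,4,6-trihydroxybenzaldehyde
Product: 2 2,6-dihydroxy-4-(methoxymethoxy)benzaldehyde
Conditions: MOMCl (1.05 equiv), K2CO3 (1.1 equiv), acetone, 0 °C to rt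
Reagents that add atoms: chloromethyl methyl ether, COCCl
Why: Williamson-type O-alkylation goes to the 4-OH, the most acidic hydroxyl and the only one not tied into the hydrogen-bonded chelate with the formyl group.

Step 2
Reactants: 2 2,6-dihydroxy-4-(methoxymethoxy)benzaldehyde
Product: 3 2-hydroxy-6-methoxy-4-(methoxymethoxy)benzaldehyde
Conditions: MeI (1.1 equiv), K2CO3 (1.1 equiv), acetone, rt to 40 °C
Reagents that add atoms: iodomethane, CI
Why: Williamson O-methylation of one of two equivalent ortho hydroxyls stops at the mono-ether because the remaining OH is then strongly chelated to the aldehyde carbonyl.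

Step 3
Reactants: 3 2-hydroxy-6-methoxy-4-(methoxymethoxy)benzaldehyde
Product: 4 2-(benzyloxy)-6-methoxy-4-(methoxymethoxy)benzaldehyde
Conditions: BnBr (1.3 equiv), K2CO3 (2 equiv), DMF, 60 °C
Reagents that add atoms: benzyl bromide, BrCc1ccccc1
Why: Williamson benzylation of the chelated phenol under forcing conditions masks the future ring oxygen with a group that later leaves by neutral hydrogenolysis, orthogonal to the MOM ether.

Step 4
Reactants: 4 2-(benzyloxy)-6-methoxy-4-(methoxymethoxy)benzaldehyde; 5 acetophenone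
Product: 7 (E)-3-[2-(benzyloxy)-6-methoxy-4-(methoxymethoxy)phenyl]-1-phenylprop-2-en-1-one, via aldol adduct 6 (not isolated)
Conditions: KOH (3 equiv), EtOH, rt, 24 h
Reagents that add atoms: none
Why: Claisen–Schmidt (crossed aldol) condensation, in which the non-enolisable, fully O-protected aldehyde accepts the acetophenone enolate and E1cB dehydration gives the E-enone that carries the whole C6–C3–C6 skeleton.

Step 5
Reactants: 7 (E)-3-[2-(benzyloxy)-6-methoxy-4-(methoxymethoxy)phenyl]-1-phenylprop-2-en-1-one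
Product: 8 3-[2-(benzyloxy)-6-methoxy-4-(methoxymethoxy)phenyl]-1-phenylpropan-1-one
Conditions: H2 (1 atm), 10% Pd/C, Ph2S (0.01 equiv), EtOAc, rt
Reagents that add atoms: none
Why: Heterogeneous hydrogenation over sulfide-poisoned palladium on carbon saturates the conjugated C=C while the aryl ketone and the benzyl and MOM ethers are left intact.

Step 6
Reactants: 8 3-[2-(benzyloxy)-6-methoxy-4-(methoxymethoxy)phenyl]-1-phenylpropan-1-one
Product: 9 (1R)-3-[2-(benzyloxy)-6-methoxy-4-(methoxymethoxy)phenyl]-1-phenylpropan-1-ol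
Conditions: (S)-Me-CBS [(S)-1-methyl-3,3-diphenyltetrahydro-1H,3H-pyrrolo[1,2-c][1,3,2]oxazaborole, 10 mol %], BH3·SMe2 (1.0 equiv), THF, −20 °C; MeOH quench
Reagents that add atoms: none
Why: Corey–Bakshi–Shibata reduction, in which the (S)-oxazaborolidine–borane complex binds the ketone with phenyl as the large group and delivers hydride as for acetophenone, giving the (R)-carbinol that will become C2.

Step 7
Reactants: 9 (1R)-3-[2-(benzyloxy)-6-methoxy-4-(methoxymethoxy)phenyl]-1-phenylpropan-1-ol
Product: 10 (1R)-3-[2-hydroxy-6-methoxy-4-(methoxymethoxy)phenyl]-1-phenylpropan-1-ol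
Conditions: H2 (1 atm), 10% Pd/C, EtOAc, rt
Reagents that add atoms: none
Why: Hydrogenolysis of the aryl benzyl ether under neutral conditions frees the phenol, while the secondary benzylic carbinol (not cleaved without acid) and the MOM ether stay untouched, so the stereocentre is kept.

Step 8
Reactants: 10 (1R)-3-[2-hydroxy-6-methoxy-4-(methoxymethoxy)phenyl]-1-phenylpropan-1-ol
Product: 11 (2S)-5-methoxy-7-(methoxymethoxy)-2-phenylchromane
Conditions: PPh3 (1.3 equiv), DIAD (diisopropyl azodicarboxylate, 1.3 equiv), THF (0.02 M), 0 °C to rt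
Reagents that add atoms: none
Why: Intramolecular Mitsunobu etherification, in which the phenol displaces the activated benzylic oxygen in a 6-exo SN2 closure with clean inversion, turning the (R)-carbinol into the (2S)-flavan.

Step 9
Reactants: 11 (2S)-5-methoxy-7-(methoxymethoxy)-2-phenylchromane
Product: 12 (2S)-8-bromo-5-methoxy-7-(methoxymethoxy)-2-phenylchromane
Conditions: NBS (1.0 equiv), CH2Cl2, −40 to 0 °C, dark
Reagents that add atoms: N-bromosuccinimide, O=C1CCC(=O)N1Br
Why: Electrophilic aromatic bromination of the phloroglucinol-type ring goes to C8, next to the tied-back ring oxygen, and not to C6, which is buttressed by two freely rotating alkoxy groups (the known preference of 5,7-dialkoxyflavans).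

Step 10
Reactants: 12 (2S)-8-bromo-5-methoxy-7-(methoxymethoxy)-2-phenylchromane
Product: 13 (2S)-8-bromo-5-methoxy-2-phenylchroman-7-ol
Conditions: HCl (2 M in MeOH), 40 °C
Reagents that add atoms: none
Why: Acid-catalysed acetal exchange passes the MOM group to methanol and frees the 7-OH, while aryl bromide, methyl ether and the flavan ring (plain phenyl at C2, no easy ionisation) are stable.

Step 11
Reactants: 12 (2S)-8-bromo-5-methoxy-7-(methoxymethoxy)-2-phenylchromane
Product: 15 (2S)-5-methoxy-7-(methoxymethoxy)-2-phenylchromane-8-carbaldehyde, via aryllithium 14 (not isolated)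
Conditions: n-BuLi (1.1 equiv), THF, −78 °C, 20 min; DMF (3 equiv), −78 to 0 °C; H2O
Reagents that add atoms: N,N-dimethylformamide, CN(C)C=O
Why: Bromine–lithium exchange at −78 °C is faster than any deprotonation and the MOM-chelated aryllithium is formylated by DMF (Bouveault formylation) exactly at C8.

Step 12
Reactants: 15 (2S)-5-methoxy-7-(methoxymethoxy)-2-phenylchromane-8-carbaldehyde
Product: 16 (2S)-6-bromo-5-methoxy-7-(methoxymethoxy)-2-phenylchromane-8-carbaldehyde
Conditions: NBS (1.05 equiv), MeCN, 0 °C to rt, dark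
Reagents that add atoms: N-bromosuccinimide, O=C1CCC(=O)N1Br
Why: Electrophilic bromination can only go to C6, the last free position of the oxygenated ring (meta to the formyl group, activated by three oxygens), and this blocks the site against self-alkylation in the coupling.

Step 13
Reactants: 16 (2S)-6-bromo-5-methoxy-7-(methoxymethoxy)-2-phenylchromane-8-carbaldehyde
Product: 18 1-[(2S)-6-bromo-5-methoxy-7-(methoxymethoxy)-2-phenylchroman-8-yl]-N,N-dimethylmethanamine, via iminium ion 17 (not isolated)
Conditions: Me2NH (2 M in THF, 3 equiv), AcOH (1.5 equiv), NaBH(OAc)3 (2 equiv), ClCH2CH2Cl, rt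
Reagents that add atoms: dimethylamine, CNC
Why: Reductive amination, in which the iminium ion formed from the aldehyde and Me2NH is reduced by NaBH(OAc)3 faster than the aldehyde itself, giving the ortho-aminomethyl (Mannich-base type) unit.

Step 14
Reactants: 18 1-[(2S)-6-bromo-5-methoxy-7-(methoxymethoxy)-2-phenylchroman-8-yl]-N,N-dimethylmethanamine
Product: 19 (2S)-6-bromo-8-[(dimethylamino)methyl]-5-methoxy-2-phenylchroman-7-ol
Conditions: HCl (2 M in MeOH), 40 °C; then aq NaHCO3
Reagents that add atoms: none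
Why: Acid-catalysed MOM transfer to methanol frees the 7-OH while the protonated amine cannot eliminate, and neutral work-up gives the phenolic Mannich base.

Step 15
Reactants: 19 (2S)-6-bromo-8-[(dimethylamino)methyl]-5-methoxy-2-phenylchroman-7-ol; 13 (2S)-8-bromo-5-methoxy-2-phenylchroman-7-ol
Product: 22 (2S)-8-bromo-6-{[(2S)-6-bromo-7-hydroxy-5-methoxy-2-phenylchroman-8-yl]methyl}-5-methoxy-2-phenylchroman-7-ol, via ammonium iodide 20 (not isolated), via ortho-quinone methide 21 (not isolated)
Conditions: MeI (3 equiv), MeCN, rt; evaporate; then 13 (1.3 equiv), K2CO3 (3 equiv), MeCN, 60 °C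
Reagents that add atoms: none
Why: N-methylation gives the trimethylammonium salt, whose phenoxide expels NMe3 to form the ortho-quinone methide; the phenoxide of 13, with C6 as its only free nucleophilic carbon, adds to the exocyclic methylene in a Michael (1,4-conjugate) addition, rearomatisation of both rings drives the C–C bond formation (O-alkylation is reversible), and neither stereocentre is touched.

Step 16
Reactants: 22 (2S)-8-bromo-6-{[(2S)-6-bromo-7-hydroxy-5-methoxy-2-phenylchroman-8-yl]methyl}-5-methoxy-2-phenylchroman-7-ol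
Product: 23 (2S)-6-{[(2S)-7-hydroxy-5-methoxy-2-phenylchroman-8-yl]methyl}-5-methoxy-2-phenylchroman-7-ol
Conditions: H2 (1 atm), 10% Pd/C, NaOAc (3 equiv), MeOH/EtOAc, rt
Reagents that add atoms: none
Why: Palladium-catalysed hydrodebromination removes both aryl bromides with NaOAc as HBr scavenger, while the diarylmethane, the ethers and the cyclic benzylic C2–O bonds survive at 1 atm and room temperature, so both (2S) centres are kept.

**Compound list**
1 | 2,4,6-trihydroxybenzaldehyde | O=Cc1c(O)cc(O)cc1O | starting material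
2 | 2,6-dihydroxy-4-(methoxymethoxy)benzaldehyde | O=Cc1c(O)cc(OCOC)cc1O | intermediate
3 | 2-hydroxy-6-methoxy-4-(methoxymethoxy)benzaldehyde | O=Cc1c(O)cc(OCOC)cc1OC | intermediate
4 | 2-(benzyloxy)-6-methoxy-4-(methoxymethoxy)benzaldehyde | O=Cc1c(OCc2ccccc2)cc(OCOC)cc1OC | intermediate
5 | acetophenone | CC(=O)c1ccccc1 | starting material
6 | 3-[2-(benzyloxy)-6-methoxy-4-(methoxymethoxy)phenyl]-3-hydroxy-1-phenylpropan-1-one (racemic aldol adduct) | O=C(CC(O)c1c(OCc2ccccc2)cc(OCOC)cc1OC)c1ccccc1 | intermediate (not isolated)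
7 | (E)-3-[2-(benzyloxy)-6-methoxy-4-(methoxymethoxy)phenyl]-1-phenylprop-2-en-1-one | O=C(/C=C/c1c(OCc2ccccc2)cc(OCOC)cc1OC)c1ccccc1 | intermediate
8 | 3-[2-(benzyloxy)-6-methoxy-4-(methoxymethoxy)phenyl]-1-phenylpropan-1-one | O=C(CCc1c(OCc2ccccc2)cc(OCOC)cc1OC)c1ccccc1 | intermediate
9 | (1R)-3-[2-(benzyloxy)-6-methoxy-4-(methoxymethoxy)phenyl]-1-phenylpropan-1-ol | O[C@H](CCc1c(OCc2ccccc2)cc(OCOC)cc1OC)c1ccccc1 | intermediate
10 | (1R)-3-[2-hydroxy-6-methoxy-4-(methoxymethoxy)phenyl]-1-phenylpropan-1-ol | O[C@H](CCc1c(O)cc(OCOC)cc1OC)c1ccccc1 | intermediate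
11 | (2S)-5-methoxy-7-(methoxymethoxy)-2-phenylchromane | COCOc1cc(OC)c2CC[C@@H](c3ccccc3)Oc2c1 | intermediate
12 | (2S)-8-bromo-5-methoxy-7-(methoxymethoxy)-2-phenylchromane | COCOc1cc(OC)c2CC[C@@H](c3ccccc3)Oc2c1Br | intermediate
13 | (2S)-8-bromo-5-methoxy-2-phenylchroman-7-ol | Oc1cc(OC)c2CC[C@@H](c3ccccc3)Oc2c1Br | intermediate
14 | [(2S)-5-methoxy-7-(methoxymethoxy)-2-phenylchroman-8-yl]lithium | COCOc1cc(OC)c2CC[C@@H](c3ccccc3)Oc2c1[Li] | intermediate (not isolated)
15 | (2S)-5-methoxy-7-(methoxymethoxy)-2-phenylchromane-8-carbaldehyde | COCOc1cc(OC)c2CC[C@@H](c3ccccc3)Oc2c1C=O | intermediate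
16 | (2S)-6-bromo-5-methoxy-7-(methoxymethoxy)-2-phenylchromane-8-carbaldehyde | COCOc1c(Br)c(OC)c2CC[C@@H](c3ccccc3)Oc2c1C=O | intermediate
17 | N-{[(2S)-6-bromo-5-methoxy-7-(methoxymethoxy)-2-phenylchroman-8-yl]methylidene}-N-methylmethanaminium acetate | COCOc1c(Br)c(OC)c2CC[C@@H](c3ccccc3)Oc2c1C=[N+](C)C.CC([O-])=O | intermediate (not isolated)
18 | 1-[(2S)-6-bromo-5-methoxy-7-(methoxymethoxy)-2-phenylchroman-8-yl]-N,N-dimethylmethanamine | COCOc1c(Br)c(OC)c2CC[C@@H](c3ccccc3)Oc2c1CN(C)C | intermediate
19 | (2S)-6-bromo-8-[(dimethylamino)methyl]-5-methoxy-2-phenylchroman-7-ol | Oc1c(Br)c(OC)c2CC[C@@H](c3ccccc3)Oc2c1CN(C)C | intermediate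
20 | 1-[(2S)-6-bromo-7-hydroxy-5-methoxy-2-phenylchroman-8-yl]-N,N,N-trimethylmethanaminium iodide | Oc1c(Br)c(OC)c2CC[C@@H](c3ccccc3)Oc2c1C[N+](C)(C)C.[I-] | intermediate (not isolated)
21 | (2S)-6-bromo-5-methoxy-8-methylidene-2-phenyl-3,4-dihydro-2H-chromen-7(8H)-one (ortho-quinone methide) | O=C1C(Br)=C(OC)C2=C(O[C@H](c3ccccc3)CC2)C1=C | intermediate (not isolated)
22 | (2S)-8-bromo-6-{[(2S)-6-bromo-7-hydroxy-5-methoxy-2-phenylchroman-8-yl]methyl}-5-methoxy-2-phenylchroman-7-ol | COc1c(Br)c(O)c(Cc2c(O)c(Br)c3c(c2OC)CC[C@@H](c2ccccc2)O3)c2c1CC[C@@H](c1ccccc1)O2 | intermediate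
23 | (2S)-6-{[(2S)-7-hydroxy-5-methoxy-2-phenylchroman-8-yl]methyl}-5-methoxy-2-phenylchroman-7-ol | COc1cc(O)c(Cc2c(O)cc3c(c2OC)CC[C@@H](c2ccccc2)O3)c2c1CC[C@@H](c1ccccc1)O2 | target

**Step count**
Total: 16 steps. Longest linear sequence: 15 steps (1 to 23 through steps 1–9 and 11–16); step 10 is the one-step side branch from 12 to 13.

**Three steps most likely to fail, with fallbacks**

Step 15 (quinone-methide coupling). The risks are competing O-alkylation, slow attack at the doubly flanked C6 of 13, and dimerisation of 21. The fallback sets out from 16 and replaces the base-triggered quinone methide by an acid-triggered benzylic cation. NaBH4 (MeOH/THF, 0 °C) reduces 16 to [(2S)-6-bromo-5-methoxy-7-(methoxymethoxy)-2-phenylchroman-8-yl]methanol F4. Sc(OTf)3 (5 mol %, CH2Cl2, 0 °C) ionises this trioxygenated benzylic alcohol in the presence of 13, whose C6 captures the cation in a Friedel–Crafts benzylation. This gives (2S)-8-bromo-6-{[(2S)-6-bromo-5-methoxy-7-(methoxymethoxy)-2-phenylchroman-8-yl]methyl}-5-methoxy-2-phenylchroman-7-ol F5. HCl in MeOH then removes the MOM group and the route is rejoined at 22.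

Step 9 (C8 versus C6 bromination). The risk is a mixture of regioisomers if the steric bias of the flavan is weaker than expected with the small OMe/OMOM pair. The fallback sets out from 10 and lets the free phenol direct the halogen before the ring is closed. NBS with catalytic i-Pr2NH (CH2Cl2, −20 °C; amine-mediated ortho delivery) brominates the only free position ortho to the OH to give (1R)-3-[3-bromo-2-hydroxy-6-methoxy-4-(methoxymethoxy)phenyl]-1-phenylpropan-1-ol F3. Mitsunobu closure of F3 (PPh3, DIAD, THF) with inversion comes back to the route at 12.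

Step 1 (mono-protection of the 4-OH). The risk is a statistical mixture of mono- and bis-MOM ethers. The fallback sets out from 1 and differentiates the oxygens by chelation. MOMCl (2.2 equiv) with i-Pr2NEt in CH2Cl2 gives 2-hydroxy-4,6-bis(methoxymethoxy)benzaldehyde F1, in which the chelated OH stays free. MeI/K2CO3 in DMF gives 2-methoxy-4,6-bis(methoxymethoxy)benzaldehyde F2. Brief treatment with catalytic I2 in MeOH at rt removes the carbonyl-chelated ortho MOM group faster than the para one, and the route is rejoined at 3, bypassing 2.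

**Further compounds**
F1 | step 1 | 2-hydroxy-4,6-bis(methoxymethoxy)benzaldehyde | O=Cc1c(O)cc(OCOC)cc1OCOC
F2 | step 1 | 2-methoxy-4,6-bis(methoxymethoxy)benzaldehyde | O=Cc1c(OC)cc(OCOC)cc1OCOC
F3 | step 9 | (1R)-3-[3-bromo-2-hydroxy-6-methoxy-4-(methoxymethoxy)phenyl]-1-phenylpropan-1-ol | O[C@H](CCc1c(OC)cc(OCOC)c(Br)c1O)c1ccccc1
F4 | step 15 | [(2S)-6-bromo-5-methoxy-7-(methoxymethoxy)-2-phenylchroman-8-yl]methanol | COCOc1c(Br)c(OC)c2CC[C@@H](c3ccccc3)Oc2c1CO
F5 | step 15 | (2S)-8-bromo-6-{[(2S)-6-bromo-5-methoxy-7-(methoxymethoxy)-2-phenylchroman-8-yl]methyl}-5-methoxy-2-phenylchroman-7-ol | COc1c(Br)c(OCOC)c(Cc2c(O)c(Br)c3c(c2OC)CC[C@@H](c2ccccc2)O3)c2c1CC[C@@H](c1ccccc1)O2
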